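## The problem

Target 21 is an isoflavan: a chroman (rings A and C) that carries the prenylated resorcinol ring B at C3.

- **Ring A substitution.** Ring A is fully differentiated: OMe at C5, free OH at C7, formyl at C8, the ring oxygen at C8a and the ring carbon at C4a. O5 must be told apart from O7, and C8 from C6.
- **Stereochemistry.** C3 (R) is the only stereocentre. Nothing else in the molecule can relay chirality to it, so it must come from a catalyst or arrive in a building block. It should never sit next to a carbonyl on the way, where it would be benzylic and enolisable.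
- **Fragile groups.** The prenyl group lies between two phenolic hydroxyls, and acid closes it onto either oxygen to a 2,2-dimethylchroman. Hydrogenation, ozone, peracids and boron tribromide are excluded for the same olefin. The chelated salicylaldehyde and two very electron-rich arenes add sensitivity to oxidants and electrophiles.
- **Consequence for protection.** All protecting groups must leave together under mild conditions at the end.
- **Enabling feature.** Ring C joins ring A through two adjacent arene carbons, C4a (C–C) and C8a (C–O), and C8a is flanked on its other side by C8, which bears the formyl carbon. An arene with iodine at C8a, hydrogen at C4a and a masked formyl group at C8 is an ortho-blocked aryl iodide of the kind a palladium/norbornene (Catellani) relay needs.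

## Retrosynthesis

**21 ⇒ 20.** Only protecting groups are removed: three MOM ethers (O7, O2′, O4′) and the C8 dioxolane. All four are acetals, so one acidic step frees them together. Benzyl and methyl ethers are ruled out by the prenyl olefin and by the need to keep the C5 methyl ether. The forward step must be mild enough to spare the prenyl group next to the freed phenols.

**20 ⇒ 7 + 19.** Ring C is cut at C4–C4a and O1–C8a, giving aryl iodide 7 and the chiral 1,3-bromohydrin 19.
- Neighbouring cuts are less attractive. O1–C2 with C4–C4a would need a carbon nucleophile at C4a of a phloroglucinol-type ring, where C6 competes. Cuts through C2–C3 or C3–C4 place C3 beside a carbonyl.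
- Here the iodide at C8a dictates which C–H reacts, and the C8 substituent is both the blocking group and the future aldehyde.
- The simplification is large: two fragments of similar size, ring A complete, the stereocentre already in 19.
- The forward reaction must alkylate C4a faster than base destroys 19, stop at one alkylation, extrude norbornene, and end with C–O rather than β-hydride elimination.

**19 ⇒ 17.** The C–Br bond and the O–H of 19 are traced back to one C–O bond of the achiral oxetane 17. The stereocentre then reduces to telling apart two enantiotopic CH2–O arms, which a chiral hydrogen-bond-donor catalyst with TMSBr is known to do for 3-aryloxetanes. Auxiliary-based alkylation or enzymatic desymmetrisation of a 2-aryl-1,3-diol would cost several more steps. The forward step must be selective with an ortho-substituted, electron-rich aryl group and must spare the MOM ethers and the olefin.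

**17 ⇒ 14 + 15.** The aryl–prenyl bond (C3′–C1″) is cut. C3′ of 14 lies between two MOM ethers and is the unique site of directed lithiation; prenyl bromide 15 is the electrophile. Prenylating before the aryl–oxetane bond would force a second metalation beside a doubly activated benzylic–allylic CH2, or an electrophilic halogenation next to the olefin.

**14 ⇒ 12 + 13, and 12 ⇒ 9 ⇒ 8.** The aryl–oxetane bond is cut to boronic acid 12 and commercial 3-iodooxetane 13 (nickel-catalysed alkyl–aryl Suzuki–Miyaura coupling). Building the oxetane from a diol would take three more steps. Boronic acid 12 comes from bromide 9 by bromine–lithium exchange, and 9 from commercial 4-bromoresorcinol 8.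

**7 ⇒ 5 ⇒ 4 ⇒ 3 ⇒ 1.** The iodide comes from bromide 5 through its aryllithium. The dioxolane and the MOM ether are protecting steps. The O5/O7 problem is solved at the start: in commercial 1 only the methoxy group next to the formyl group can chelate BCl3, so only that ether is cleaved.

## Roads not taken

**Alternative 1:** Ring B would be built last by a photochemical Danheiser benzannulation.
- *Cut and key step.* Irradiation of diazo enone A2 with prenyl siloxyalkyne A3 would trigger Wolff rearrangement, [2+2] cycloaddition, 4π opening and 6π closure to phenol A1.
- *Merits.* The reaction class is established and runs under neutral conditions. Ring B is formed with the prenyl group placed unambiguously and with O2′ and O4′ already differentiated, with no directed metalation. On precedent for the key step and on the handling of ring B this road is better than the chosen one.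
- *Weak points.* Ring C and C3 must be made beforehand by separate asymmetric chemistry, through a chroman-3-carbaldehyde whose stereocentre is enolisable. A1 has O7 methylated and no carbon at C8. Late formylation would have to choose C8 over C6 and over the more nucleophilic ring B phenol, and the following 7-O-demethylation would need a Lewis acid next to the prenyl group.
- *Comparison.* The chosen plan offers convergence (branches of four and five steps), a ring A that is complete before the union, and a stereocentre made in one catalytic step.

**Alternative 2:** Ring C would be formed at the lactone level by carbene catalysis.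
- *Cut and key step.* CsF would unmask an o-quinone methide from silyl ether benzyl bromide A6, a chiral triazolium-derived carbene would turn acyl imidazole A5 into an azolium enolate, and C3–C4 then O1–C2 bond formation would give dihydrocoumarin A4.
- *Merits.* Stereocentre and ring are created together under catalyst control, and this formal [4+2] class has good precedent. In both respects it is ahead of the chosen plan.
- *Weak points.* In A4, C3 is benzylic and α to the lactone carbonyl, so fluoride and carbene base can erode the enantiomeric purity. The lactone must be reduced to the cyclic ether in two further steps. Ring A again arrives as the 5,7-dimethyl ether without the C8 carbon, with the same late formylation and demethylation problem.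
- *Comparison.* The chosen plan offers a C3 that is never activated, C2 at the right oxidation level from the start, and every ring A substituent in place.

**Alternative 3:** The same C4–C4a and O1–C2 connections would be made with ring A as nucleophile.
- *Cut and key step.* 3,5-Dimethoxyphenol A8 would add through its ortho carbon to the iminium ion of 2-arylacrolein A9, a chiral primary amine salt would direct protonation at C3, and hemiacetal closure would give lactol A7.
- *Merits.* It is the shortest road on paper, metal-free, and starts from a commercial phenol. In step count and simplicity it beats the chosen plan.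
- *Weak points.* Enantioselective protonation of an α-aryl enamine is hard to control. A7 equilibrates with its open hydroxy aldehyde, whose α-aryl stereocentre can racemise. A8 can react at C4 or at oxygen instead of C2. Ionic deoxygenation of the lactol needs acid and silane in the presence of MOM ethers and the prenyl group. Ring A is again incomplete.
- *Comparison.* The chosen plan offers a stereocentre fixed and configurationally inert before the union, and no ring A chemistry after it.

Key step: step 10

Assumption: the squaramide antipode that gives the (R)-bromohydrin is assigned by analogy with simpler 3-aryloxetanes; both antipodes are equally accessible, so the route does not depend on the assignment.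
Assumption: in the fallback to step 9 the lipase is taken to acylate the (S)-alcohol faster; if the preference is the reverse, alcohol and acetate exchange roles.

## Route

Step 1
Reactants: 1 2-bromo-4,6-dimethoxybenzaldehyde
Product: 3 2-bromo-6-hydroxy-4-methoxybenzaldehyde, via aryl dichloroborinate 2 (not isolated)
Conditions: BCl3 (1.2 equiv), CH2Cl2, −78 → 0 °C; then H2O
Reagents that add atoms: none
Why: Chelation-controlled aryl methyl ether cleavage: BCl3 bridges the formyl oxygen and the adjacent methoxy group and chloride removes that methyl group only. The para methoxy group (the later C5–OMe) cannot chelate and should stay.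

Step 2
Reactants: 3 2-bromo-6-hydroxy-4-methoxybenzaldehyde
Product: 4 2-bromo-4-methoxy-6-(methoxymethoxy)benzaldehyde
Conditions: MOMCl, iPr2NEt, CH2Cl2, 0 °C → rt
Reagents that add atoms: chloromethyl methyl ether, COCCl
Why: Williamson-type O-alkylation of the chelated phenol. The MOM ether masks O7 against the basic annulation and leaves with the other acetals at the end.

Step 3
Reactants: 4 2-bromo-4-methoxy-6-(methoxymethoxy)benzaldehyde
Product: 5 2-[2-bromo-4-methoxy-6-(methoxymethoxy)phenyl]-1,3-dioxolane
Conditions: TMSOCH2CH2OTMS, TMSOTf (5 mol%), CH2Cl2, −78 → −20 °C; pyridine quench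
Reagents that add atoms: 1,2-bis(trimethylsilyloxy)ethane, C[Si](C)(C)OCCO[Si](C)(C)C
Why: Silyl-transfer acetalisation is irreversible (hexamethyldisiloxane forms) and needs no free protic acid, so the hindered, electron-rich aldehyde should be masked without loss of the aryl MOM ether. The dioxolane is the ortho blocking group of the key step.

Step 4
Reactants: 5 2-[2-bromo-4-methoxy-6-(methoxymethoxy)phenyl]-1,3-dioxolane
Product: 7 2-[2-iodo-4-methoxy-6-(methoxymethoxy)phenyl]-1,3-dioxolane, via aryllithium 6 (not isolated)
Conditions: n-BuLi, THF, −78 °C; then I2, −78 °C → rt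
Reagents that add atoms: iodine, II
Why: Bromine–lithium exchange at −78 °C is faster than MOM-directed deprotonation, and the aryllithium, held by the neighbouring dioxolane oxygens, is trapped by iodine. The iodide is wanted for fast oxidative addition in the Catellani reaction.

Step 5
Reactants: 8 4-bromobenzene-1,3-diol (4-bromoresorcinol)
Product: 9 1-bromo-2,4-bis(methoxymethoxy)benzene
Conditions: MOMCl (2.5 equiv), iPr2NEt, CH2Cl2, 0 °C → rt
Reagents that add atoms: chloromethyl methyl ether, COCCl
Why: Double Williamson-type O-alkylation. The two MOM ethers later direct lithiation to the carbon between them and are removed in the last step.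

Step 6
Reactants: 9 1-bromo-2,4-bis(methoxymethoxy)benzene
Product: 12 [2,4-bis(methoxymethoxy)phenyl]boronic acid, via aryllithium 10 (not isolated), via lithium aryltriisopropoxyborate 11 (not isolated)
Conditions: n-BuLi, THF, −78 °C; B(OiPr)3, −78 °C → rt; aq. NH4Cl
Reagents that add atoms: triisopropyl borate, CC(C)OB(OC(C)C)OC(C)C; water, O
Why: Bromine–lithium exchange, borylation and hydrolysis of the borate on work-up. Exchange at −78 °C outruns ortho-deprotonation, so boron ends up only at the former C–Br carbon.

Step 7
Reactants: 12 [2,4-bis(methoxymethoxy)phenyl]boronic acid; 13 3-iodooxetane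
Product: 14 3-[2,4-bis(methoxymethoxy)phenyl]oxetane
Conditions: NiI2 (6 mol%), trans-2-aminocyclohexanol hydrochloride (6 mol%), NaHMDS (2 equiv), iPrOH, 80 °C
Reagents that add atoms: none
Why: Nickel-catalysed alkyl–aryl Suzuki–Miyaura coupling of a secondary alkyl iodide, a method established for 3-iodooxetane with arylboronic acids. The oxetane and the MOM ethers are stable to the basic alcoholic medium.

Step 8
Reactants: 14 3-[2,4-bis(methoxymethoxy)phenyl]oxetane; 15 1-bromo-3-methylbut-2-ene (prenyl bromide)
Product: 17 3-[2,4-bis(methoxymethoxy)-3-(3-methylbut-2-en-1-yl)phenyl]oxetane, via aryllithium 16 (not isolated)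
Conditions: n-BuLi, THF, 0 °C; CuBr·SMe2 (10 mol%), then 15, −78 °C → rt
Reagents that add atoms: none
Why: Directed ortho-metalation: the proton between the two MOM ethers is the most acidic and the best coordinated, so lithiation should occur there alone. Copper-catalysed allylic substitution with prenyl bromide should give the linear prenyl arene, and the oxetane is inert to n-BuLi without a Lewis acid.

Step 9
Reactants: 17 3-[2,4-bis(methoxymethoxy)-3-(3-methylbut-2-en-1-yl)phenyl]oxetane
Product: 19 (2R)-3-bromo-2-[2,4-bis(methoxymethoxy)-3-(3-methylbut-2-en-1-yl)phenyl]propan-1-ol, via trimethylsilyl ether 18 (not isolated)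
Conditions: TMSBr (1.3 equiv), chiral arylpyrrolidine-tert-leucine squaramide (5 mol%, antipode giving R), tBuOMe, −78 °C; then aq. citric acid, THF, 0 °C
Reagents that add atoms: bromotrimethylsilane, C[Si](C)(C)Br
Why: Enantioselective desymmetrising ring opening of a 3-aryloxetane by TMSBr under chiral squaramide hydrogen-bond-donor catalysis, a known reaction of this substrate class. The catalyst-bound bromide attacks one of the two enantiotopic CH2–O carbons of the silylated oxetane in an SN2 sense, which sets the stereocentre under catalyst control. Low temperature and near-stoichiometric TMSBr should spare the MOM ethers and the olefin.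

Step 10
Reactants: 7 2-[2-iodo-4-methoxy-6-(methoxymethoxy)phenyl]-1,3-dioxolane; 19 (2R)-3-bromo-2-[2,4-bis(methoxymethoxy)-3-(3-methylbut-2-en-1-yl)phenyl]propan-1-ol
Product: 20 2-{(3R)-3-[2,4-bis(methoxymethoxy)-3-(3-methylbut-2-en-1-yl)phenyl]-5-methoxy-7-(methoxymethoxy)-3,4-dihydro-2H-chromen-8-yl}-1,3-dioxolane
Conditions: Pd(OAc)2 (10 mol%), XPhos (20 mol%), norbornene (2 equiv), Cs2CO3 (3 equiv), 1,4-dioxane, 100 °C
Reagents that add atoms: none
Why: Proposed new method: zerovalent palladium should insert into the C8a–I bond of 7, norbornene should insert, and the only free ortho C–H (C4a) should be palladated to an aryl–norbornyl palladacycle of divalent palladium; oxidative addition of the primary C–Br bond of 19 (to tetravalent palladium) and C–C reductive elimination would form C4–C4a, after which the doubly ortho-substituted arene extrudes norbornene and the tethered hydroxyl, deprotonated at palladium by Cs2CO3, closes O1–C8a by C–O reductive elimination; the closest known reaction types are the palladium/norbornene annulation of aryl iodides with epoxides to 2,3-dihydrobenzofurans, ortho alkylation with ipso amination by bromoalkylamines to tetrahydroquinolines, and the palladium-catalysed intramolecular etherification of 3-(2-halophenyl)propanols to chromans. Ring C closes by aryl C–O reductive elimination from a seven-membered oxapalladacycle, which gives the six-membered ring in a formal [3+3] sense. No stereocentre is formed: C3 arrives in 19, no bond to it is made or broken, and it carries no acidifying group, so its configuration should persist. Single alkylation is secured by the substrate, because C8 bears the dioxolane and only C4a has a hydrogen; the same ortho substituent drives norbornene extrusion. Selectivity for the aryl iodide over the alkyl bromide at zerovalent palladium, and for C–C before C–O coupling, rests on fast norbornene insertion, and the bulky electron-rich XPhos is chosen to favour C–O reductive elimination over β-hydride loss from the alkoxide. The weak, heterogeneous base in dioxane should leave 19 largely un-ionised in solution, which limits reversion to oxetane 17 and elimination of HBr.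

Step 11
Reactants: 20 2-{(3R)-3-[2,4-bis(methoxymethoxy)-3-(3-methylbut-2-en-1-yl)phenyl]-5-methoxy-7-(methoxymethoxy)-3,4-dihydro-2H-chromen-8-yl}-1,3-dioxolane
Product: 21 (3R)-3-[2,4-dihydroxy-3-(3-methylbut-2-en-1-yl)phenyl]-7-hydroxy-5-methoxy-3,4-dihydro-2H-chromene-8-carbaldehyde
Conditions: 3 M aq. HCl, MeOH–THF, 45 °C
Reagents that add atoms: water, O
Why: Acid-catalysed hydrolysis of the dioxolane and cleavage of the three MOM acetals, a standard end game for prenylated polyphenols. Methanol captures the methoxymethyl cations as dimethoxymethane, and moderate temperature and short time are meant to keep the prenyl group from closing onto the freed phenols. C3 is not involved.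

## Compound list

1 | 2-bromo-4,6-dimethoxybenzaldehyde | COc1cc(Br)c(C=O)c(OC)c1 | starting material
2 | 3-bromo-2-formyl-5-methoxyphenyl dichloroborinate | COc1cc(Br)c(C=O)c(OB(Cl)Cl)c1 | intermediate
3 | 2-bromo-6-hydroxy-4-methoxybenzaldehyde | COc1cc(O)c(C=O)c(Br)c1 | intermediate
4 | 2-bromo-4-methoxy-6-(methoxymethoxy)benzaldehyde | COCOc1cc(OC)cc(Br)c1C=O | intermediate
5 | 2-[2-bromo-4-methoxy-6-(methoxymethoxy)phenyl]-1,3-dioxolane | COCOc1cc(OC)cc(Br)c1C1OCCO1 | intermediate
6 | [2-(1,3-dioxolan-2-yl)-5-methoxy-3-(methoxymethoxy)phenyl]lithium | [Li]c1cc(OC)cc(OCOC)c1C1OCCO1 | intermediate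
7 | 2-[2-iodo-4-methoxy-6-(methoxymethoxy)phenyl]-1,3-dioxolane | COCOc1cc(OC)cc(I)c1C1OCCO1 | intermediate
8 | 4-bromobenzene-1,3-diol | Oc1ccc(Br)c(O)c1 | starting material
9 | 1-bromo-2,4-bis(methoxymethoxy)benzene | COCOc1ccc(Br)c(OCOC)c1 | intermediate
10 | [2,4-bis(methoxymethoxy)phenyl]lithium | [Li]c1ccc(OCOC)cc1OCOC | intermediate
11 | lithium [2,4-bis(methoxymethoxy)phenyl]tri(propan-2-yloxy)borate | [Li+].CC(C)O[B-](OC(C)C)(OC(C)C)c1ccc(OCOC)cc1OCOC | intermediate
12 | [2,4-bis(methoxymethoxy)phenyl]boronic acid | OB(O)c1ccc(OCOC)cc1OCOC | intermediate
13 | 3-iodooxetane | IC1COC1 | starting material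
14 | 3-[2,4-bis(methoxymethoxy)phenyl]oxetane | COCOc1ccc(C2COC2)c(OCOC)c1 | intermediate
15 | 1-bromo-3-methylbut-2-ene | CC(C)=CCBr | starting material
16 | [2,6-bis(methoxymethoxy)-3-(oxetan-3-yl)phenyl]lithium | [Li]c1c(OCOC)ccc(C2COC2)c1OCOC | intermediate
17 | 3-[2,4-bis(methoxymethoxy)-3-(3-methylbut-2-en-1-yl)phenyl]oxetane | COCOc1ccc(C2COC2)c(OCOC)c1CC=C(C)C | intermediate
18 | {(2R)-3-bromo-2-[2,4-bis(methoxymethoxy)-3-(3-methylbut-2-en-1-yl)phenyl]propoxy}trimethylsilane | BrC[C@H](c1ccc(OCOC)c(CC=C(C)C)c1OCOC)CO[Si](C)(C)C | intermediate
19 | (2R)-3-bromo-2-[2,4-bis(methoxymethoxy)-3-(3-methylbut-2-en-1-yl)phenyl]propan-1-ol | BrC[C@H](c1ccc(OCOC)c(CC=C(C)C)c1OCOC)CO | intermediate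
20 | 2-{(3R)-3-[2,4-bis(methoxymethoxy)-3-(3-methylbut-2-en-1-yl)phenyl]-5-methoxy-7-(methoxymethoxy)-3,4-dihydro-2H-chromen-8-yl}-1,3-dioxolane | COc1cc(OCOC)c(C3OCCO3)c2c1C[C@H](c1ccc(OCOC)c(CC=C(C)C)c1OCOC)CO2 | intermediate
21 | (3R)-3-[2,4-dihydroxy-3-(3-methylbut-2-en-1-yl)phenyl]-7-hydroxy-5-methoxy-3,4-dihydro-2H-chromene-8-carbaldehyde | COc1cc(O)c(C=O)c2c1C[C@H](c1ccc(O)c(CC=C(C)C)c1O)CO2 | target

## Step count and least certain steps

Total: 11 steps. Longest linear sequence: 7 steps (steps 5 to 11, from 8). The ring A branch (steps 1 to 4) joins at step 10.

**Step 10 (key step).**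
- *What may go wrong.* The β-branched primary bromide may add too slowly to the palladacycle, which then collapses with norbornene or is reduced at the ipso carbon. Base may consume 19 by re-closure to the oxetane or by loss of HBr. The final alkoxide of divalent palladium may undergo β-hydride elimination instead of C–O reductive elimination.
- *Fallback.* It separates the two bond formations, uses established reaction types, sets out from 19 and 7 and returns at 20. Acetylation of 19 (Ac2O, pyridine) would give the bromo acetate F1, an electrophile with no free hydroxyl that can be used in excess. Catellani ortho-alkylation of 7 with F1, terminated by ipso borylation (Pd(OAc)2, a triarylphosphine, norbornene, B2pin2, Cs2CO3), would give the aryl pinacolboronate acetate F2. NaOH/H2O2 would oxidise the C–B bond and saponify the ester to the phenol alcohol F3. Mitsunobu cyclisation (PPh3, DIAD, THF) would then close ring C at O1–C2 instead of O1–C8a and give 20. This removes the alkoxide-borne failures; it still relies on the ortho-alkylation itself.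

**Step 9.**
- *What may go wrong.* Enantioselectivity may be eroded, because the ortho MOM ether can assist an uncatalysed background opening and may disturb catalyst recognition. Some silylative cleavage of the MOM ethers by TMSBr is a lesser risk.
- *Fallback.* It changes the source of enantiopurity, sets out from 17 and returns at 19. Uncatalysed opening of 17 with TMSBr (CH2Cl2, −40 °C) would give the racemic silyl ether F4 and, after aqueous work-up, the racemic bromohydrin F5. Lipase-catalysed acetylation (Burkholderia cepacia lipase, vinyl acetate, tBuOMe) would resolve F5, leaving (R)-alcohol 19 and forming the (S)-acetate F6. F6 is not wasted: KOtBu in THF cleaves the ester and closes the alkoxide onto the bromide, which returns achiral oxetane 17 for another pass.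

**Step 11.**
- *What may go wrong.* Protic acid may cyclise the prenyl group onto the freed ortho phenols before the last MOM ether has left.
- *Fallback.* It replaces hydrolysis by protecting-group exchange, sets out from 20 and returns at 21. TESOTf with 2,2′-bipyridyl in MeCN, followed by water, should exchange the three aryl MOM ethers for triethylsilyl ethers and open the dioxolane to the aldehyde, giving the tris(triethylsilyl) ether aldehyde F7. Buffered fluoride (TBAF, AcOH, THF, 0 °C) would then give 21 without free strong acid ever meeting the free phenols.

**Step 7.**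
- *What may go wrong.* The electron-rich ortho-alkoxy boronic acid may protodeboronate in the hot basic alcohol faster than it transmetalates.
- *Fallback.* It avoids the boron reagent, sets out from 9 and 13 and returns at 14. Nickel-catalysed reductive cross-electrophile coupling of aryl bromide 9 with 13 (NiI2, 4,4′-di-tert-butyl-2,2′-bipyridine, Zn, DMA, 60 °C) is a known way to join aryl bromides to oxetan-3-yl halides. It makes no new compound and also removes step 6.

## Further compounds

F1 | step 10 | (2R)-3-bromo-2-[2,4-bis(methoxymethoxy)-3-(3-methylbut-2-en-1-yl)phenyl]propyl acetate | BrC[C@H](c1ccc(OCOC)c(CC=C(C)C)c1OCOC)COC(C)=O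
F2 | step 10 | (2R)-2-[2,4-bis(methoxymethoxy)-3-(3-methylbut-2-en-1-yl)phenyl]-3-[3-(1,3-dioxolan-2-yl)-6-methoxy-4-(methoxymethoxy)-2-(4,4,5,5-tetramethyl-1,3,2-dioxaborolan-2-yl)phenyl]propyl acetate | COc1cc(OCOC)c(C2OCCO2)c(B2OC(C)(C)C(C)(C)O2)c1C[C@H](c1ccc(OCOC)c(CC=C(C)C)c1OCOC)COC(C)=O
F3 | step 10 | 2-(1,3-dioxolan-2-yl)-6-{(2R)-2-[2,4-bis(methoxymethoxy)-3-(3-methylbut-2-en-1-yl)phenyl]-3-hydroxypropyl}-5-methoxy-3-(methoxymethoxy)phenol | COc1cc(OCOC)c(C2OCCO2)c(O)c1C[C@H](c1ccc(OCOC)c(CC=C(C)C)c1OCOC)CO
F4 | step 9 | racemic {3-bromo-2-[2,4-bis(methoxymethoxy)-3-(3-methylbut-2-en-1-yl)phenyl]propoxy}trimethylsilane | BrCC(c1ccc(OCOC)c(CC=C(C)C)c1OCOC)CO[Si](C)(C)C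
F5 | step 9 | racemic 3-bromo-2-[2,4-bis(methoxymethoxy)-3-(3-methylbut-2-en-1-yl)phenyl]propan-1-ol | BrCC(c1ccc(OCOC)c(CC=C(C)C)c1OCOC)CO
F6 | step 9 | (2S)-3-bromo-2-[2,4-bis(methoxymethoxy)-3-(3-methylbut-2-en-1-yl)phenyl]propyl acetate | BrC[C@@H](c1ccc(OCOC)c(CC=C(C)C)c1OCOC)COC(C)=O
F7 | step 11 | (3R)-3-[3-(3-methylbut-2-en-1-yl)-2,4-bis(triethylsilyloxy)phenyl]-5-methoxy-7-(triethylsilyloxy)-3,4-dihydro-2H-chromene-8-carbaldehyde | COc1cc(O[Si](CC)(CC)CC)c(C=O)c2c1C[C@H](c1ccc(O[Si](CC)(CC)CC)c(CC=C(C)C)c1O[Si](CC)(CC)CC)CO2
F0 | step 7 | none | none
A1 | alternative 1 | 6-[(3R)-5,7-dimethoxychroman-3-yl]-2-(3-methylbut-2-enyl)-3-(triisopropylsilyloxy)phenol | COc1cc(OC)cc2c1C[C@H](c1ccc(O[Si](C(C)C)(C(C)C)C(C)C)c(CC=C(C)C)c1O)CO2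
A2 | alternative 1 | (E)-1-diazo-4-[(3R)-5,7-dimethoxychroman-3-yl]but-3-en-2-one | COc1cc(OC)cc2c1C[C@H](/C=C/C(=O)C=[N+]=[N-])CO2
A3 | alternative 1 | triisopropyl[(5-methylhex-4-en-1-yn-1-yl)oxy]silane | CC(C)=CCC#CO[Si](C(C)C)(C(C)C)C(C)C
A4 | alternative 2 | (3R)-3-[2,4-bis(methoxymethoxy)-3-(3-methylbut-2-enyl)phenyl]-5,7-dimethoxychroman-2-one | COc1cc(OC)cc2c1C[C@H](c1ccc(OCOC)c(CC=C(C)C)c1OCOC)C(=O)O2
A5 | alternative 2 | 2-[2,4-bis(methoxymethoxy)-3-(3-methylbut-2-enyl)phenyl]-1-(1H-imidazol-1-yl)ethan-1-one | O=C(Cc1ccc(OCOC)c(CC=C(C)C)c1OCOC)n1ccnc1
A6 | alternative 2 | [2-(bromomethyl)-3,5-dimethoxyphenoxy](tert-butyl)dimethylsilane | COc1cc(OC)c(CBr)c(O[Si](C)(C)C(C)(C)C)c1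
A7 | alternative 3 | (3R)-3-[2,4-bis(methoxymethoxy)-3-(3-methylbut-2-enyl)phenyl]-5,7-dimethoxychroman-2-ol (anomer mixture) | COc1cc(OC)cc2c1C[C@H](c1ccc(OCOC)c(CC=C(C)C)c1OCOC)C(O)O2
A8 | alternative 3 | 3,5-dimethoxyphenol | COc1cc(O)cc(OC)c1
A9 | alternative 3 | 2-[2,4-bis(methoxymethoxy)-3-(3-methylbut-2-enyl)phenyl]prop-2-enal | C=C(C=O)c1ccc(OCOC)c(CC=C(C)C)c1OCOC
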